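## Retrosynthetic overview

1. Rings A and B are bought, and ring C is the only ring made. It is closed last by disconnecting O1–C2 of the target flavanone to a 2'-hydroxychalcone. This enantioselective oxa-Michael closure sets the sole stereocentre, C2 (S).
2. The 7-OH passes through that step as a TBS ether. It is put on after chalcone formation and removed in the cyclisation flask.
3. Disconnecting Cα=Cβ of the chalcone gives the Claisen–Schmidt partners: the 3,5-diprenyl-2,4-dihydroxyacetophenone and 4-methoxybenzaldehyde.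
4. Two aryl–CH2 disconnections of that acetophenone lead to resacetophenone and two equivalents of prenyl bromide.

**Assumption:** the sense of induction of cat-A in the new C2-setting step is checked on the first run by chiral HPLC and ECD against (2S)-flavanones, and the route is written for the enantiomer of the tert-leucine-derived catalyst that delivers 2S.

**Catalyst cat-A** (preformed by Staudinger reaction of the azido-thiourea with the phosphine, not a route compound; configuration not encoded in the SMILES): 1-[3,5-bis(trifluoromethyl)phenyl]-3-[3,3-dimethyl-1-{[tris(4-methoxyphenyl)-λ5-phosphanylidene]amino}butan-2-yl]thiourea.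
SMILES: COc1ccc(cc1)P(=NCC(NC(=S)Nc1cc(cc(c1)C(F)(F)F)C(F)(F)F)C(C)(C)C)(c1ccc(OC)cc1)c1ccc(OC)cc1

## Route

**Step 1**
Reactants: 1 2',4'-dihydroxyacetophenone (resacetophenone); 2 prenyl bromide (1-bromo-3-methylbut-2-ene, 2.2 equiv)
Product: 5 1-[2,4-dihydroxy-3,5-bis(3-methylbut-2-en-1-yl)phenyl]ethan-1-one, via 3-prenylresacetophenone 3 (not isolated), via 5-prenylresacetophenone 4 (not isolated)
Conditions: KOH (2.3 equiv), H2O, 0 °C to rt, 24 h; then 1 M HCl; chromatography (recovered mono-prenyl material is resubmitted)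
Reagents that add atoms: none
Why: This is a phenoxide C-alkylation (nuclear prenylation, SN2 at the primary carbon of 2): in water the strongly solvated oxygen of the ambident resorcinolate is shielded, so alkylation occurs on carbon at the two positions activated by both oxygens (C3 and C5), both mono-adducts 3 and 4 converge on 5, no stereocentre is formed, and the modest yield typical of this known reaction (about 25–35 %) is affordable in a first step on bulk chemicals.

**Step 2**
Reactants: 5 1-[2,4-dihydroxy-3,5-bis(3-methylbut-2-en-1-yl)phenyl]ethan-1-one; 6 4-methoxybenzaldehyde (1.3 equiv)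
Product: 8 (E)-1-[2,4-dihydroxy-3,5-bis(3-methylbut-2-en-1-yl)phenyl]-3-(4-methoxyphenyl)prop-2-en-1-one (2',4'-dihydroxy-4-methoxy-3',5'-diprenylchalcone), via aldol adduct 7 (not isolated)
Conditions: KOH (50 % aq, 12 equiv), EtOH, Ar, rt, 48 h; then cold 1 M HCl to pH 5; chromatography or crystallisation to remove any racemic flavanone
Reagents that add atoms: none
Why: In this Claisen–Schmidt condensation (aldol addition, then E1cB dehydration) only the methyl ketone can enolise and only 6 can act as the acceptor, loss of water from 7 is driven by the extended conjugation and gives the E-alkene, prenyl groups and phenoxides are inert to hydroxide, and no stereocentre remains.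

**Step 3**
Reactants: 8 2',4'-dihydroxy-4-methoxy-3',5'-diprenylchalcone
Product: 9 (E)-1-[4-(tert-butyldimethylsilyloxy)-2-hydroxy-3,5-bis(3-methylbut-2-en-1-yl)phenyl]-3-(4-methoxyphenyl)prop-2-en-1-one
Conditions: TBSCl (1.15 equiv), imidazole (2.5 equiv), DMF, 0 °C to rt
Reagents that add atoms: tert-butyldimethylsilyl chloride (TBSCl), CC(C)(C)[Si](C)(C)Cl
Why: This is a chemoselective phenol O-silylation in which the 2'-OH stays free because it is locked in the hydrogen bond to the ketone, while the more acidic 4'-OH is masked so that it cannot protonate the basic catalyst of step 4 and turn the ketone into an unreactive vinylogous carboxylate.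

**Step 4**
Reactants: 9 4'-O-TBS-2'-hydroxy-4-methoxy-3',5'-diprenylchalcone
Product: 12 (2S)-7-hydroxy-2-(4-methoxyphenyl)-6,8-bis(3-methylbut-2-en-1-yl)-2,3-dihydro-4H-chromen-4-one (the target flavanone), via enolate ion pair 10 (not isolated), via 7-O-TBS flavanone 11 (not isolated)
Conditions: cat-A (10 mol %, enantiomer giving (2S)-11), 4 Å MS, toluene (0.1 M), −20 °C, 48–72 h, stopped at the conversion plateau; then AcOH (2 equiv), TBAF (1.3 equiv), THF, 0 °C, same flask
Reagents that add atoms: none
Why: Proposed new method: enantioselective 6-endo-trig intramolecular oxa-Michael addition of a simple (not α-ester-activated) 2'-hydroxychalcone under bifunctional iminophosphorane–thiourea (BIMP) catalysis: with the 4'-OH masked the chelated 2'-OH is the only acidic site, and the iminophosphorane (several pK units stronger than a cinchona quinuclidine) converts it into a tight phenoxide/iminophosphonium ion pair in toluene; the thiourea N–H pair binds the ketone oxygen, which replaces the internal O–H···O=C chelate given up on deprotonation and on rotation about the aryl–CO bond into the reactive conformer (enone s-trans, phenoxide over Cβ) and also lowers the enone LUMO; the tert-butyl group and the P-aryl wall of the chosen enantiomer leave only the Si face of Cβ open to the phenoxide, so C2 is set as S in enolate 10, and the P–N–H+ unit protonates 10 at C3 to release 11 and the free base; the only racemisation path is the E1cB reverse reaction through the same transition states, which at −20 °C is slower than ring closure by the factor Keq and is shut off by the AcOH quench, after which buffered fluoride removes the TBS group without touching C2; the closest known reaction types are the tertiary-amine/thiourea-catalysed cyclisation of α-ester-activated 2'-hydroxychalcones and BIMP-catalysed intramolecular oxa-Michael additions of alcohols to unsaturated esters and amides, whereas unactivated chalcones have so far given only moderate ee with cinchona bases or chiral ammonium ion pairs.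

## Compound list

1 | 2',4'-dihydroxyacetophenone (resacetophenone) | CC(=O)c1ccc(O)cc1O | starting material
2 | prenyl bromide (1-bromo-3-methylbut-2-ene) | CC(C)=CCBr | starting material
3 | 1-[2,4-dihydroxy-3-(3-methylbut-2-en-1-yl)phenyl]ethan-1-one | CC(=O)c1ccc(O)c(CC=C(C)C)c1O | intermediate
4 | 1-[2,4-dihydroxy-5-(3-methylbut-2-en-1-yl)phenyl]ethan-1-one | CC(=O)c1cc(CC=C(C)C)c(O)cc1O | intermediate
5 | 1-[2,4-dihydroxy-3,5-bis(3-methylbut-2-en-1-yl)phenyl]ethan-1-one | CC(=O)c1cc(CC=C(C)C)c(O)c(CC=C(C)C)c1O | intermediate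
6 | 4-methoxybenzaldehyde (p-anisaldehyde) | COc1ccc(C=O)cc1 | starting material
7 | 1-[2,4-dihydroxy-3,5-bis(3-methylbut-2-en-1-yl)phenyl]-3-hydroxy-3-(4-methoxyphenyl)propan-1-one (racemic aldol adduct) | COc1ccc(C(O)CC(=O)c2cc(CC=C(C)C)c(O)c(CC=C(C)C)c2O)cc1 | intermediate
8 | (E)-1-[2,4-dihydroxy-3,5-bis(3-methylbut-2-en-1-yl)phenyl]-3-(4-methoxyphenyl)prop-2-en-1-one | COc1ccc(/C=C/C(=O)c2cc(CC=C(C)C)c(O)c(CC=C(C)C)c2O)cc1 | intermediate
9 | (E)-1-[4-(tert-butyldimethylsilyloxy)-2-hydroxy-3,5-bis(3-methylbut-2-en-1-yl)phenyl]-3-(4-methoxyphenyl)prop-2-en-1-one | COc1ccc(/C=C/C(=O)c2cc(CC=C(C)C)c(O[Si](C)(C)C(C)(C)C)c(CC=C(C)C)c2O)cc1 | intermediate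
10 | (2S)-7-(tert-butyldimethylsilyloxy)-2-(4-methoxyphenyl)-6,8-bis(3-methylbut-2-en-1-yl)-2H-chromen-4-ol (drawn as the enol; present as its iminophosphonium enolate ion pair) | COc1ccc([C@@H]2C=C(O)c3cc(CC=C(C)C)c(O[Si](C)(C)C(C)(C)C)c(CC=C(C)C)c3O2)cc1 | intermediate
11 | (2S)-7-(tert-butyldimethylsilyloxy)-2-(4-methoxyphenyl)-6,8-bis(3-methylbut-2-en-1-yl)-2,3-dihydro-4H-chromen-4-one | COc1ccc([C@@H]2CC(=O)c3cc(CC=C(C)C)c(O[Si](C)(C)C(C)(C)C)c(CC=C(C)C)c3O2)cc1 | intermediate
12 | (2S)-7-hydroxy-2-(4-methoxyphenyl)-6,8-bis(3-methylbut-2-en-1-yl)-2,3-dihydro-4H-chromen-4-one (the target flavanone) | COc1ccc([C@@H]2CC(=O)c3cc(CC=C(C)C)c(O)c(CC=C(C)C)c3O2)cc1 | target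

## Step count

Total step count: 4
Longest linear sequence: 4 (1 → 5 → 8 → 9 → 12)

## Steps most likely to fail

**Step 4 (the proposed new step).**

*Risks:* The enone carries donors on both aryl rings and is a weak acceptor. The cyclisation is an equilibrium, so conversion stops at a plateau. Leftover 9 comes back as 8 after the fluoride treatment and is recycled. The ee erodes if the reaction is left too long. The 2'-phenoxide could pick up silyl groups from other molecules. The level of induction is untested.

*Fallback:* This is known chemistry whose stereo-defining step is again organocatalytic. It sets out from 5 and comes back at 11. 5 is silylated (TBSCl, imidazole, DMF) to the 4-O-TBS acetophenone F1. The dianion of F1 (LiHMDS, 3.2 equiv, THF, −78 °C) is C-acylated with Boc2O in a Claisen-type acylation to give the tert-butyl β-keto ester F2. Knoevenagel condensation of F2 with 6 (piperidine/AcOH, toluene, 4 Å MS) gives the alkylidene β-keto ester F3. F3 then undergoes the established cyclisation of such doubly activated acceptors. The catalyst is a 9-amino-9-deoxy-epi-cinchona 3,5-bis(trifluoromethyl)phenyl thiourea (10 mol %, toluene, −25 °C), in the pseudoenantiomer that gives 2S. The product is the 3-tert-butoxycarbonyl flavanone F4, whose C3 is labile. Mild ester cleavage (85 % H3PO4, toluene, rt) is chosen over hot sulfonic acid to spare the prenyl groups and the silyl ether. It gives the β-keto acid F5, which loses CO2 at 40 °C to give 11. The weakly basic catalyst cannot reopen the decarboxylated flavanone, so the ee holds. 11 is then desilylated with TBAF/AcOH as in step 4.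

**Step 1.**

*Risks:* The reaction gives a mixture of O-prenyl ethers, mono-adducts and dearomatised 3,3-diprenyl products, so the yield of 5 is low and the separation tedious.

*Fallback:* It sets out from 1 and comes back at 5, and it replaces ambident-anion alkylation with cross-coupling at predefined positions. Iodination of 1 (I2, HIO3, aq EtOH) gives 3,5-diiodo-2,4-dihydroxyacetophenone F6. MOMCl/NaH in DMF converts F6 into the bis-MOM ether F7. Double Stille coupling of F7 with tributyl(3-methylbut-2-en-1-yl)stannane (Pd(PPh3)4, DMF, 90 °C) gives the bis-MOM diprenyl acetophenone F8. Brief treatment of F8 with HCl in MeOH gives 5.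

**Step 2.**

*Risks:* The acetophenone is a bis-phenoxide under the conditions and 6 is an electron-rich aldehyde, so the condensation is slow. Hydroxide can also cyclise part of 8 to racemic 12, which must be removed completely.

*Fallback:* It sets out from 5 and comes back at 12, and it moves the masking of the 4-OH ahead of the condensation with a base-stable group. MOMCl (1.2 equiv) with K2CO3 in acetone gives the 4-O-MOM acetophenone F9, in which the chelated 2-OH stays free. KOH/EtOH condensation of F9 with 6 proceeds through the aldol adduct F10 to the 4'-O-MOM chalcone F11. F11 is submitted to the cat-A conditions of step 4 (catalyst enantiomer chosen for the configuration of F13) in place of 9. It passes through the enolate F12 to the (2S)-7-O-MOM flavanone F13. HCl in MeOH at rt cleaves F13 to 12.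

## Further compounds

F1 | step 4 | 1-[4-(tert-butyldimethylsilyloxy)-2-hydroxy-3,5-bis(3-methylbut-2-en-1-yl)phenyl]ethan-1-one | CC(=O)c1cc(CC=C(C)C)c(O[Si](C)(C)C(C)(C)C)c(CC=C(C)C)c1O
F2 | step 4 | tert-butyl 3-[4-(tert-butyldimethylsilyloxy)-2-hydroxy-3,5-bis(3-methylbut-2-en-1-yl)phenyl]-3-oxopropanoate | CC(C)(C)OC(=O)CC(=O)c1cc(CC=C(C)C)c(O[Si](C)(C)C(C)(C)C)c(CC=C(C)C)c1O
F3 | step 4 | tert-butyl 2-[4-(tert-butyldimethylsilyloxy)-2-hydroxy-3,5-bis(3-methylbut-2-en-1-yl)benzoyl]-3-(4-methoxyphenyl)prop-2-enoate (E/Z mixture) | COc1ccc(C=C(C(=O)OC(C)(C)C)C(=O)c2cc(CC=C(C)C)c(O[Si](C)(C)C(C)(C)C)c(CC=C(C)C)c2O)cc1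
F4 | step 4 | tert-butyl (2S)-7-(tert-butyldimethylsilyloxy)-2-(4-methoxyphenyl)-6,8-bis(3-methylbut-2-en-1-yl)-4-oxochromane-3-carboxylate (C3 labile) | COc1ccc([C@@H]2C(C(=O)OC(C)(C)C)C(=O)c3cc(CC=C(C)C)c(O[Si](C)(C)C(C)(C)C)c(CC=C(C)C)c3O2)cc1
F5 | step 4 | (2S)-7-(tert-butyldimethylsilyloxy)-2-(4-methoxyphenyl)-6,8-bis(3-methylbut-2-en-1-yl)-4-oxochromane-3-carboxylic acid (C3 labile) | COc1ccc([C@@H]2C(C(=O)O)C(=O)c3cc(CC=C(C)C)c(O[Si](C)(C)C(C)(C)C)c(CC=C(C)C)c3O2)cc1
F6 | step 1 | 1-(2,4-dihydroxy-3,5-diiodophenyl)ethan-1-one | CC(=O)c1cc(I)c(O)c(I)c1O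
F7 | step 1 | 1-[3,5-diiodo-2,4-bis(methoxymethoxy)phenyl]ethan-1-one | CC(=O)c1cc(I)c(OCOC)c(I)c1OCOC
F8 | step 1 | 1-[2,4-bis(methoxymethoxy)-3,5-bis(3-methylbut-2-en-1-yl)phenyl]ethan-1-one | CC(=O)c1cc(CC=C(C)C)c(OCOC)c(CC=C(C)C)c1OCOC
F9 | step 2 | 1-[2-hydroxy-4-(methoxymethoxy)-3,5-bis(3-methylbut-2-en-1-yl)phenyl]ethan-1-one | CC(=O)c1cc(CC=C(C)C)c(OCOC)c(CC=C(C)C)c1O
F10 | step 2 | 3-hydroxy-1-[2-hydroxy-4-(methoxymethoxy)-3,5-bis(3-methylbut-2-en-1-yl)phenyl]-3-(4-methoxyphenyl)propan-1-one (racemic) | COc1ccc(C(O)CC(=O)c2cc(CC=C(C)C)c(OCOC)c(CC=C(C)C)c2O)cc1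
F11 | step 2 | (E)-1-[2-hydroxy-4-(methoxymethoxy)-3,5-bis(3-methylbut-2-en-1-yl)phenyl]-3-(4-methoxyphenyl)prop-2-en-1-one | COc1ccc(/C=C/C(=O)c2cc(CC=C(C)C)c(OCOC)c(CC=C(C)C)c2O)cc1
F12 | step 2 | (2S)-7-(methoxymethoxy)-2-(4-methoxyphenyl)-6,8-bis(3-methylbut-2-en-1-yl)-2H-chromen-4-ol (enol form of the enolate) | COc1ccc([C@@H]2C=C(O)c3cc(CC=C(C)C)c(OCOC)c(CC=C(C)C)c3O2)cc1
F13 | step 2 | (2S)-7-(methoxymethoxy)-2-(4-methoxyphenyl)-6,8-bis(3-methylbut-2-en-1-yl)-2,3-dihydro-4H-chromen-4-one | COc1ccc([C@@H]2CC(=O)c3cc(CC=C(C)C)c(OCOC)c(CC=C(C)C)c3O2)cc1
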